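**Retrosynthetic overview**

- Target 12 ← tribenzyl ether 11 (debenzylation) ← (R)-lactone 9 plus aldehyde 10 (Claisen–Schmidt condensation at the C8 acetyl group) ← 4-phenylcoumarin 8 (asymmetric conjugate reduction sets C4).
- Key disconnection: the pyranone ring (ring B) of 8 is cut at C2–C3 and at C4–C4a, leading back to O-aryl thiocarbamate 4 and silyl alkyne 5, joined by one [Cp*RhCl2]2-catalysed C–H annulation.
- Enabling feature: on the phloroglucinol ring (ring A), C4a–H is the only free position ortho to the lactone oxygen O1, because the other ortho carbon, C8, carries the acyl group. O1 can therefore carry C2 as a thiocarbamate, which steers the metal to C4a and is then attacked by C3.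
- Ring order: ring A is bought (phloroacetophenone 1); ring B is closed in step 3, which also brings in the 4-phenyl ring (ring C); the 4-hydroxyphenyl ring (ring D) enters with aldehyde 10 in step 5.

Key step: step 3

Assumption: the facial sense of the chiral catalysts (step 4 and its fallback) is taken from simpler 4-substituted coumarins; if a model run shows the opposite sense, the mirror-image ligand is used.

**Route**

Step 1
Reactants: 1 1-(2,4,6-trihydroxyphenyl)ethan-1-one
Product: 2 1-[2,4-bis(benzyloxy)-6-hydroxyphenyl]ethan-1-one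
Conditions: BnBr (2.05 equiv), K2CO3, DMF, rt
Reagents that add atoms: benzyl bromide, SMILES BrCc1ccccc1
Why: Williamson etherification alkylates the 4-OH and one of the two equivalent ortho-OH groups, while the last ortho-OH stays locked in a hydrogen bond to the ketone and remains free as the future O1.

Step 2
Reactants: 2 1-[2,4-bis(benzyloxy)-6-hydroxyphenyl]ethan-1-one; 3 dimethylthiocarbamoyl chloride
Product: 4 O-[2-acetyl-3,5-bis(benzyloxy)phenyl] N,N-dimethylcarbamothioate
Conditions: NaH (1.05 equiv), DMF, 0 °C; then 3, 60 °C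
Reagents that add atoms: none
Why: O-thiocarbamoylation of the sodium phenoxide (the standard preparation of O-aryl thiocarbamates) places the future C2 on O1, and no stereocentre is formed.

Step 3
Reactants: 4 O-[2-acetyl-3,5-bis(benzyloxy)phenyl] N,N-dimethylcarbamothioate; 5 trimethyl(phenylethynyl)silane
Product: 8 8-acetyl-5,7-bis(benzyloxy)-4-phenyl-2H-chromen-2-one, via 3-silyl thione 6 (not isolated), via 3-silyl coumarin 7 (not isolated)
Conditions: [Cp*RhCl2]2 (cat.), AgOTf (cat.), Cu(OAc)2·H2O (2 equiv), t-AmOH, 120 °C; then Bu4NF, AcOH, THF, rt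
Reagents that add atoms: water, SMILES O
Why: The thiocarbonyl sulfur binds the Cp*Rh cation made from [Cp*RhCl2]2 and AgOTf and directs acetate-assisted C–H metalation to C4a; alkyne 5 then inserts into the Rh–C4a bond (new C4–C4a bond), the alkenyl–Rh carbon C3 adds to the thiocarbonyl carbon C2 (new C2–C3 bond), and loss of dimethylamine frees the catalyst and leaves thione 6. The closest known reaction type is the annulation of O-aryl thiocarbamates with internal alkynes to coumarins under the same catalyst system. Ring B is closed by 6-exo-trig attack of C3 on the C=S carbon. No stereocentre is formed here, since C4 becomes sp2 and is set in step 4. The step needs site selectivity, secured by the acetyl group that blocks C8, and insertion regioselectivity, secured by the silyl group, which should end on the Rh-bound carbon (C3) and so place phenyl on C4. Cu(OAc)2·H2O then exchanges sulfur for oxygen to give 7, and fluoride removes the C3 silyl group to give 8.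

Step 4
Reactants: 8 8-acetyl-5,7-bis(benzyloxy)-4-phenyl-2H-chromen-2-one
Product: 9 (4R)-8-acetyl-5,7-bis(benzyloxy)-4-phenyl-3,4-dihydro-2H-chromen-2-one
Conditions: Cu(OAc)2·H2O (cat.), (R)-DTBM-SEGPHOS (cat.), (EtO)2MeSiH (1.2 equiv), t-BuOH (1.2 equiv), toluene, 0 °C
Reagents that add atoms: none
Why: CuH carrying the chiral bisphosphine delivers hydride to one face of C4 of the unsaturated lactone and tert-butanol protonates the enolate (asymmetric conjugate reduction, known for 4-arylcoumarins), so the ligand sets C4 as R, while the acetyl group, twisted between two ortho substituents, is expected to react much more slowly.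

Step 5
Reactants: 9 (4R)-8-acetyl-5,7-bis(benzyloxy)-4-phenyl-3,4-dihydro-2H-chromen-2-one; 10 4-(benzyloxy)benzaldehyde
Product: 11 (4R)-5,7-bis(benzyloxy)-8-[(2E)-3-[4-(benzyloxy)phenyl]prop-2-enoyl]-4-phenyl-3,4-dihydro-2H-chromen-2-one
Conditions: BF3·OEt2 (3 equiv), 1,4-dioxane, rt
Reagents that add atoms: none
Why: Boron trifluoride promotes enolisation of the methyl ketone and condensation with the non-enolisable aldehyde (acid-mediated Claisen–Schmidt condensation), which should give the E-enone under thermodynamic control without the base that would open the aryl lactone; C4 is not touched.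

Step 6
Reactants: 11 (4R)-5,7-bis(benzyloxy)-8-[(2E)-3-[4-(benzyloxy)phenyl]prop-2-enoyl]-4-phenyl-3,4-dihydro-2H-chromen-2-one
Product: 12 (4R)-5,7-dihydroxy-8-[(2E)-3-(4-hydroxyphenyl)prop-2-enoyl]-4-phenyl-3,4-dihydro-2H-chromen-2-one
Conditions: BCl3 (6 equiv), C6HMe5 (9 equiv), CH2Cl2, −78 °C; then aq. NaHCO3
Reagents that add atoms: none
Why: Boron trichloride cleaves the three aryl benzyl ethers at low temperature while pentamethylbenzene traps the benzyl cations (Lewis acid debenzylation with a cation scavenger), conditions expected to leave the enone, the aryl lactone and the C4 stereocentre untouched.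

**Compound list**

1 | 1-(2,4,6-trihydroxyphenyl)ethan-1-one | CC(=O)c1c(O)cc(O)cc1O | starting material
2 | 1-[2,4-bis(benzyloxy)-6-hydroxyphenyl]ethan-1-one | CC(=O)c1c(O)cc(OCc2ccccc2)cc1OCc1ccccc1 | intermediate
3 | dimethylthiocarbamoyl chloride | CN(C)C(=S)Cl | starting material
4 | O-[2-acetyl-3,5-bis(benzyloxy)phenyl] N,N-dimethylcarbamothioate | CC(=O)c1c(OC(=S)N(C)C)cc(OCc2ccccc2)cc1OCc1ccccc1 | intermediate
5 | trimethyl(phenylethynyl)silane | C[Si](C)(C)C#Cc1ccccc1 | starting material
6 | 8-acetyl-5,7-bis(benzyloxy)-4-phenyl-3-(trimethylsilyl)-2H-chromene-2-thione (3-silyl thione) | S=C1C([Si](C)(C)C)=C(c2ccccc2)c2c(OCc3ccccc3)cc(OCc3ccccc3)c(C(C)=O)c2O1 | intermediate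
7 | 8-acetyl-5,7-bis(benzyloxy)-4-phenyl-3-(trimethylsilyl)-2H-chromen-2-one (3-silyl coumarin) | O=C1C([Si](C)(C)C)=C(c2ccccc2)c2c(OCc3ccccc3)cc(OCc3ccccc3)c(C(C)=O)c2O1 | intermediate
8 | 8-acetyl-5,7-bis(benzyloxy)-4-phenyl-2H-chromen-2-one | O=C1C=C(c2ccccc2)c2c(OCc3ccccc3)cc(OCc3ccccc3)c(C(C)=O)c2O1 | intermediate
9 | (4R)-8-acetyl-5,7-bis(benzyloxy)-4-phenyl-3,4-dihydro-2H-chromen-2-one | O=C1C[C@H](c2ccccc2)c2c(OCc3ccccc3)cc(OCc3ccccc3)c(C(C)=O)c2O1 | intermediate
10 | 4-(benzyloxy)benzaldehyde | O=Cc1ccc(OCc2ccccc2)cc1 | starting material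
11 | (4R)-5,7-bis(benzyloxy)-8-[(2E)-3-[4-(benzyloxy)phenyl]prop-2-enoyl]-4-phenyl-3,4-dihydro-2H-chromen-2-one | O=C1C[C@H](c2ccccc2)c2c(OCc3ccccc3)cc(OCc3ccccc3)c(C(=O)/C=C/c3ccc(OCc4ccccc4)cc3)c2O1 | intermediate
12 | (4R)-5,7-dihydroxy-8-[(2E)-3-(4-hydroxyphenyl)prop-2-enoyl]-4-phenyl-3,4-dihydro-2H-chromen-2-one | O=C1C[C@H](c2ccccc2)c2c(O)cc(O)c(C(=O)/C=C/c3ccc(O)cc3)c2O1 | target

**Step count and risks**

Total step count: 6. Longest linear sequence: 6 steps (1 to 12).

Steps most likely to fail:

1. Step 3. The C4a–H lies between the thiocarbamate oxygen and a benzyloxy group, so metalation may be slow. The alkyne may also insert in the reverse sense, or lose its silyl group and homocouple before it inserts. Fallback: from 2, esterification with 3-phenylpropiolic acid (DCC, DMAP, CH2Cl2) should give 2-acetyl-3,5-bis(benzyloxy)phenyl 3-phenylprop-2-ynoate F1. AuCl3/AgOTf-catalysed intramolecular hydroarylation of this aryl alkynoate (1,2-dichloroethane, 50 °C), in which C4a attacks the phenyl-bearing alkyne carbon, should then give coumarin 8, where the route is rejoined before step 4.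

2. Step 4. The acetyl ketone may undergo competing 1,2-reduction, the lactone may be over-reduced to the lactol, and facial discrimination may be weak next to the 5-benzyloxy group. Fallback: from 2, esterification with propiolic acid (DCC, CH2Cl2, 0 °C) should give 2-acetyl-3,5-bis(benzyloxy)phenyl prop-2-ynoate F2, and AuCl3/AgOTf-catalysed cyclisation should give 8-acetyl-5,7-bis(benzyloxy)-2H-chromen-2-one F3. Asymmetric 1,4-addition of phenylboronic acid (Rh(acac)(C2H4)2, (R)-SEGPHOS, dioxane/H2O, 60 °C) then installs the phenyl group and the C4 stereocentre together without touching ketone or lactone, and gives 9, where the route is rejoined before step 5.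

3. Step 5. Enolisation of the doubly ortho-substituted methyl ketone may be sluggish, and benzyl ethers may be cleaved by the Lewis acid on long reaction times. Fallback: from 9, the boron enolate of the methyl ketone is formed selectively (Bu2BOTf, i-Pr2NEt, CH2Cl2, −78 °C) and added to aldehyde 10 to give (4R)-5,7-bis(benzyloxy)-8-[3-[4-(benzyloxy)phenyl]-3-hydroxypropanoyl]-4-phenyl-3,4-dihydro-2H-chromen-2-one F4 as a mixture of carbinol epimers. A separate acid-catalysed dehydration (TsOH cat., toluene, 50 °C) should then give 11, where the route is rejoined before step 6.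

Further compounds
F1 | step 3 | 2-acetyl-3,5-bis(benzyloxy)phenyl 3-phenylprop-2-ynoate | CC(=O)c1c(OC(=O)C#Cc2ccccc2)cc(OCc2ccccc2)cc1OCc1ccccc1
F2 | step 4 | 2-acetyl-3,5-bis(benzyloxy)phenyl prop-2-ynoate | CC(=O)c1c(OC(=O)C#C)cc(OCc2ccccc2)cc1OCc1ccccc1
F3 | step 4 | 8-acetyl-5,7-bis(benzyloxy)-2H-chromen-2-one | O=C1C=Cc2c(OCc3ccccc3)cc(OCc3ccccc3)c(C(C)=O)c2O1
F4 | step 5 | (4R)-5,7-bis(benzyloxy)-8-[3-[4-(benzyloxy)phenyl]-3-hydroxypropanoyl]-4-phenyl-3,4-dihydro-2H-chromen-2-one | O=C1C[C@H](c2ccccc2)c2c(OCc3ccccc3)cc(OCc3ccccc3)c(C(=O)CC(O)c3ccc(OCc4ccccc4)cc3)c2O1
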